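Structural features

The target is one cyclobutane ring in which C1 and C3 each carry the carbonyl of an N-acyl-5,6-dihydropyridin-2(1H)-one (an imide nitrogen inside an unsaturated six-membered lactam) and C2 and C4 each carry a 3,4,5-trimethoxyphenyl ring, a head-to-tail arrangement. All four ring carbons are contiguous stereocentres and every neighbouring pair is trans, so the two aryl groups are cis to each other across the ring, the two acyl groups likewise, and the molecule has mirror symmetry (meso), which means that only relative configuration has to be controlled. C1 and C3 are α to a carbonyl and can be equilibrated, and all-trans is the most stable arrangement, whereas the aryl-bearing carbons C2 and C4 cannot be corrected once they are set. The fragile parts are the two imides, which pass their acyl group to nucleophiles and hydrolyse easily, and the conjugated C=C bonds of the lactams, which are Michael acceptors and would not survive hydrogenation; both argue for attaching the lactams last. The real difficulty is therefore the four-membered ring itself with head-to-tail regiochemistry and a cis relationship between C2 and C4, which a light-induced dimerisation of the corresponding cinnamoyl imide does not guarantee. The key step exploits the fact that C2 and C4 are each bonded to both C1 and C3: C2 and C4 can start as the two carbons of a diarylalkyne, C1 and C3 can each arrive as a carbene carbon that forms both of its ring bonds at once, and the extra C2–C4 bond that this leaves (the central bond of a bicyclo[1.1.0]butane) is removed afterwards by adding hydrogen to one face, which makes the aryl groups cis.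

Logic of the disconnections

The two exocyclic imide C–N bonds of 12 are cut first. The lactam rings are the most fragile part of the molecule (acyl transfer, conjugate addition, reduction) and should enter last. The cut leaves 8 and two molecules of 9, so twelve ring atoms and both Michael acceptors leave the problem and its symmetry is restored. The forward step must acylate a weakly nucleophilic lactam nitrogen twice at hindered acyl groups, which is why 8 is activated as 10 and 9 as 11. It must also leave the acyl-bearing stereocentres alone, a mild demand because they already hold the most stable configuration.

Between 8 and 7 no skeletal bond is cut; only the acyl C–O bonds change from acid to ethyl ester. The ester is the oxidation level at which the acyl-bearing carbons can be equilibrated by alkoxide, so their configuration need not be controlled kinetically anywhere earlier. The forward step demands that the aryl-bearing carbons of 7 are already cis and that equilibration is finished before hydrolysis locks the configuration.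

Going back from 7 to 6, a bond is added: the two benzylic C–H bonds at the aryl-bearing carbons are replaced by a bond between those carbons, the central bond of a bicyclo[1.1.0]butane. This turns the one relationship that cannot be corrected later, the cis arrangement of the aryl-bearing carbons, into a consequence of ring geometry. Two stereocentres collapse into bridgeheads whose fusion can only be cis, and the perimeter becomes accessible by (2+1) additions. The forward hydrogenolysis must cleave only this bond and must place both hydrogens on one face.

In 6 the two bonds from one ester-bearing flap carbon to the two bridgeheads are cut together. Both bonds start from a carbon that carries one hydrogen and one ester, which is exactly what 4 delivers as a carbene. One ring and one carbon leave, and the achiral 5 remains. The forward step needs the carbene to add to a hindered, strained double bond on the face anti to the existing ester, faster than 5 is opened and faster than 4 dimerises.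

The same cut is repeated in 5: the two bonds from the remaining ester-bearing carbon to the two aryl-bearing carbons. This uses the symmetry a second time, leaves the acyclic, symmetric 3 and uses 4 again. The forward step is the cyclopropenation of an internal alkyne, which has to compete with carbene dimerisation and stop after one addition.

Finally one aryl–alkynyl bond of 3 is cut, a standard cross-coupling bond. This leaves the two commercial arenes 1 and 2. The forward coupling only has to avoid homocoupling of 2.

Other disconnections considered

Alternative 1: The ring is bought and not built. The cut removes the aryl–C2 bond and the C3–carbon bond from 3-(dicyanomethyl)-N-(quinolin-8-yl)-2-(3,4,5-trimethoxyphenyl)cyclobutane-1-carboxamide A1, which goes back to N-(quinolin-8-yl)cyclobut-2-ene-1-carboxamide A2, malononitrile A3 and 1.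
- Forward key step: Pd(OAc)2, held by the bidentate quinolinyl amide, activates the ring double bond of A2. The anion of A3 attacks C3 on the face away from palladium, the palladacycle adds 1 oxidatively (divalent to tetravalent palladium), and reductive elimination passes the aryl group to C2 on the palladium face. The aryl group therefore ends cis to the amide and the dicyanomethyl group trans to the aryl group.
- In its favour: two bonds and two stereocentres form in one operation with an outcome fixed by mechanism, and no diazo compound or strained bicyclic intermediate is needed. The aryl groups would enter one at a time, which makes this plan better than the chosen one for analogues with two different aryl groups. In predictability of the key step it is at least the equal of the chosen plan.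
- Against it here: A1 holds only one of the two aryl groups, so C4 would still need an amide-directed C–H arylation with 1. The dicyanomethyl group would have to be degraded oxidatively to a carboxyl group. The directing amide sits cis to the aryl group and would have to be epimerised and then cleaved. The twofold symmetry of the target is not used.
- Comparison: on structure, this plan decorates a preformed ring atom by atom, whereas the chosen plan assembles the ring from the four substituent-bearing carbons. On mechanism, it is a divalent/tetravalent palladium cycle with a removable auxiliary against two carbene transfers and a hydrogenolysis. On step economy it is estimated at ten or more steps against six, which decides against it.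

Alternative 2: The cut is made inside both arenes. In each ring of dimethyl all-trans-2,4-bis(4-hydroxy-3,5-dimethoxyphenyl)cyclobutane-1,3-dicarboxylate A4 the C2–C3 and C5–C6 bonds are broken, which leads back to the cyclobutane-1,3-diyl bis(vinamidinium) salt A5 and two molecules of 1,3-dimethoxypropan-2-one A6.
- Forward key step: KOtBu forms the enolate of A6, which condenses twice with each vinamidinium unit (addition, loss of dimethylamine, second addition, aromatisation). This (3+3) benzannulation closes both benzene rings as 2,6-dimethoxyphenols, and O-methylation would then give the ring pattern of the target.
- In its favour: the configuration of the cyclobutane is settled on a small aliphatic precursor before any arene exists. There is no transition metal, no diazo compound and no strained intermediate, which makes it the better plan on hazard. A4 with its free phenols is a better entry to 4-hydroxy analogues than anything in the chosen route. From the all-trans diester onward the endgame is the same, so there the two plans are equal.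
- Against it here: bonds are spent on making 3,4,5-trimethoxyphenyl rings that are available ready-made. The real problem, a cis relationship between the two carbons that will carry the arenes, is moved unsolved into the synthesis of A5. The strongly basic double condensation has to spare two enolisable esters on a strained ring, and an extra methylation is needed.
- Comparison: on structure it builds the periphery onto the core, and the chosen plan builds the core from the periphery. On mechanism it is ionic condensation chemistry against carbene chemistry. On step economy it is estimated at well over ten steps and is clearly longer.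

Alternative 3: The cut is a ring bond of the cyclobutane together with one amide C–N bond. Methyl all-trans-3-(but-3-en-1-ylcarbamoyl)-2,4-bis(3,4,5-trimethoxyphenyl)cyclobutane-1-carboxylate A7 is traced back to the five-membered α-diazoketone methyl 3-diazo-4-oxo-2,5-bis(3,4,5-trimethoxyphenyl)cyclopentane-1-carboxylate A8 and but-3-en-1-amine A9.
- Forward key step: light expels dinitrogen from A8, the aryl-bearing α-carbon migrates to the carbene carbon with retention (Wolff rearrangement), the ring contracts to a cyclobutylketene, and A9 adds to the ketene to give the amide.
- In its favour: five-membered rings are easier to make and to equilibrate than four-membered ones, and the migrating carbon keeps its configuration. The carbene is generated within the molecule, so neither bimolecular carbene dimerisation nor a bicyclobutane has to be managed; in this respect it is the better plan. The butenyl amide prepares one lactam ring for N-acryloylation and ring-closing metathesis. In its reliance on loss of dinitrogen from a diazo compound as driving force it is the equal of the chosen plan.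
- Against it here: the target is symmetric, yet A7 carries one acyl group as an amide and the other as a methyl ester, so the second side has to be hydrolysed and amidated and both lactams built in further steps. A8 itself needs a stereodefined 2,5-diarylcyclopentanone and a diazo transfer next to an aryl-bearing carbon. The new stereocentre is set by protonation of the amide enol, probably from the face away from the two cis aryl groups, so an epimerisation would still be needed.
- Comparison: on structure it reaches the ring by contraction of a larger ring, and the chosen plan by two additions to an alkyne. On mechanism both pass through carbenes. On step economy it is estimated at twelve or more steps against six.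

Key step: step 3

Remark on the chemistry: the target is a meso compound, so all descriptors express relative configuration and no absolute stereocontrol is needed. Precursor 5 is kept as the ethyl ester with only hydrogen opposite the ester on its sp3 carbon, and both ester groups are ethyl so that ethoxide can equilibrate them later without transesterification. Compound 4 is used as its commercial solution, added by syringe pump and never concentrated.

Step 1
Reactants: 1 5-iodo-1,2,3-trimethoxybenzene; 2 5-ethynyl-1,2,3-trimethoxybenzene
Product: 3 1,2-bis(3,4,5-trimethoxyphenyl)ethyne
Conditions: Pd(PPh3)2Cl2 (2 mol%), CuI (4 mol%), Et3N, THF, degassed, rt to 50 °C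
Reagents that add atoms: none
Why: Sonogashira coupling: the aryl iodide adds oxidatively to zerovalent palladium at low temperature, the copper acetylide of 2 transmetallates and reductive elimination forms the aryl–alkynyl bond; degassing suppresses Glaser homocoupling of 2, and no stereocentre is formed.

Step 2
Reactants: 3 1,2-bis(3,4,5-trimethoxyphenyl)ethyne; 4 ethyl diazoacetate
Product: 5 ethyl 2,3-bis(3,4,5-trimethoxyphenyl)cycloprop-2-ene-1-carboxylate
Conditions: Rh2(OAc)4 (1 mol%), 4 (1.5 equiv, syringe pump), CH2Cl2, rt; unreacted 3 recovered
Reagents that add atoms: none
Why: Cyclopropenation of an alkyne by a divalent-rhodium carbenoid, a (2+1) addition: the electron-rich diarylalkyne suits the electrophilic carbenoid and slow addition of 4 keeps carbene dimerisation low; 5 is achiral because its ester-bearing carbon lies on a mirror plane, so nothing has to be controlled.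

Step 3
Reactants: 5 ethyl 2,3-bis(3,4,5-trimethoxyphenyl)cycloprop-2-ene-1-carboxylate; 4 ethyl diazoacetate
Product: 6 diethyl exo,exo-1,3-bis(3,4,5-trimethoxyphenyl)bicyclo[1.1.0]butane-2,4-dicarboxylate (both esters on the outer side of the fold, both flap hydrogens endo)
Conditions: Cu(acac)2 (5 mol%), 4 (3 equiv, syringe pump), PhMe, 80 °C, base-washed glassware
Reagents that add atoms: none
Why: Cu(acac)2 is reduced by the diazo ester to monovalent copper, which takes up 4 with loss of dinitrogen to give an electrophilic copper carbene. The carbene carbon forms both of its new bonds to C2 and C3 of 5 in one concerted, asynchronous (2+1) addition across the strained, aryl-activated double bond; the closest known reaction type is the copper-catalysed cyclopropanation of alkenes with diazoacetates, which is known for 1,2-diarylcyclopropene-3-carboxylates and gives 1,3-diarylbicyclobutane-2,4-dicarboxylates. The second three-membered ring therefore closes by a cheletropic-type addition along the former double bond, which becomes the central bond of the bicyclo[1.1.0]butane, and the ring fusion can only be cis. The configuration at the old ester carbon is controlled by the substrate: the ester on the sp3 carbon of 5 covers one face of the double bond, the carbenoid comes in on the other, and that ester ends exo. The new ester carbon is controlled by the approach geometry: its ester turns away from the fold and from the hydrogen on the opposite flap and should also end exo. The step needs chemoselectivity for addition over ring-opening of 5 to a vinylcarbene (which would lead to a furan) and over carbene dimerisation; the raised energy of the strained π bond, the two donor aryl groups, the weakly Lewis-acidic acetylacetonate ligands and the low stationary concentration of 4 should secure it. The exo or endo outcome at the new carbon is not critical, because both ester carbons are equilibrated in step 5.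

Step 4
Reactants: 6 diethyl exo,exo-1,3-bis(3,4,5-trimethoxyphenyl)bicyclo[1.1.0]butane-2,4-dicarboxylate
Product: 7 diethyl all-trans-2,4-bis(3,4,5-trimethoxyphenyl)cyclobutane-1,3-dicarboxylate (aryl groups cis to each other, each ester trans to both neighbouring aryl groups)
Conditions: H2 (1 atm), 10% Pd/C, K2CO3 (cat.), EtOAc, rt
Reagents that add atoms: none
Why: Catalytic hydrogenolysis of the central bond of a bicyclobutane, its most strained and doubly benzylic σ bond: both hydrogens should pass from the palladium surface into the positions the broken bond leaves, i.e. onto one face, so the two aryl groups swing to the other face and end cis to each other and, for the exo,exo diester, trans to both esters; an ester that ends cis to the aryl groups (from endo material or the opposite delivery mode) is corrected in step 5, and K2CO3 keeps the support from opening 6 through a benzylic cation.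

Step 5
Reactants: 7 diethyl all-trans-2,4-bis(3,4,5-trimethoxyphenyl)cyclobutane-1,3-dicarboxylate
Product: 8 all-trans-2,4-bis(3,4,5-trimethoxyphenyl)cyclobutane-1,3-dicarboxylic acid
Conditions: NaOEt (0.3 equiv), EtOH, reflux; then NaOH, H2O, reflux; HCl to pH 1
Reagents that add atoms: sodium hydroxide, [Na+].[OH-] (oxygen of each carboxyl OH)
Why: Thermodynamic epimerisation through the ester enolates (ethoxide in ethanol, so no transesterification) places each ester trans to its two aryl neighbours, the most stable arrangement, and the following saponification (acyl–oxygen cleavage by hydroxide) locks it because carboxylates no longer enolise; the aryl-bearing carbons are not acidic and keep the cis relationship set in step 4.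

Step 6
Reactants: 8 all-trans-2,4-bis(3,4,5-trimethoxyphenyl)cyclobutane-1,3-dicarboxylic acid; 9 5,6-dihydropyridin-2(1H)-one
Product: 12 all-trans-1,1'-[2,4-bis(3,4,5-trimethoxyphenyl)cyclobutane-1,3-dicarbonyl]bis(5,6-dihydropyridin-2(1H)-one) (target), via all-trans-2,4-bis(3,4,5-trimethoxyphenyl)cyclobutane-1,3-dicarbonyl dichloride 10 (not isolated), via lithium 2-oxo-5,6-dihydropyridin-1(2H)-ide 11 (not isolated)
Conditions: (COCl)2, DMF (cat.), CH2Cl2, 0 °C to rt, evaporate; 9 (2.1 equiv), LiN(SiMe3)2 (2.05 equiv), THF, −78 °C, added to 10 in THF, −78 to −20 °C; aq. NH4Cl
Reagents that add atoms: oxalyl chloride, O=C(Cl)C(Cl)=O (chlorine atoms of 10 only); lithium bis(trimethylsilyl)amide, [Li+].C[Si](C)(C)[N-][Si](C)(C)C (lithium of 11 only)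
Why: Acid chloride formation with oxalyl chloride under Vilsmeier-type catalysis, then N-acylation of the lithium amidate of the lactam by addition–elimination; the non-nucleophilic amide base and the low temperature protect the conjugated lactam from conjugate addition, and the α-carbons are not at risk because their hydrogens are shielded by the two flanking cis aryl groups and the acyl groups already hold their thermodynamically preferred trans positions.

Compound list

1 | 5-iodo-1,2,3-trimethoxybenzene | COc1cc(I)cc(OC)c1OC | starting material
2 | 5-ethynyl-1,2,3-trimethoxybenzene | C#Cc1cc(OC)c(OC)c(OC)c1 | starting material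
3 | 1,2-bis(3,4,5-trimethoxyphenyl)ethyne | COc1cc(C#Cc2cc(OC)c(OC)c(OC)c2)cc(OC)c1OC | intermediate
4 | ethyl diazoacetate | CCOC(=O)C=[N+]=[N-] | starting material
5 | ethyl 2,3-bis(3,4,5-trimethoxyphenyl)cycloprop-2-ene-1-carboxylate (achiral) | CCOC(=O)C1C(c2cc(OC)c(OC)c(OC)c2)=C1c1cc(OC)c(OC)c(OC)c1 | intermediate
6 | diethyl exo,exo-1,3-bis(3,4,5-trimethoxyphenyl)bicyclo[1.1.0]butane-2,4-dicarboxylate | CCOC(=O)[C@@H]1[C@@]2(c3cc(OC)c(OC)c(OC)c3)[C@H](C(=O)OCC)[C@@]12c1cc(OC)c(OC)c(OC)c1 | intermediate
7 | diethyl all-trans-2,4-bis(3,4,5-trimethoxyphenyl)cyclobutane-1,3-dicarboxylate (meso) | CCOC(=O)[C@H]1[C@H](c2cc(OC)c(OC)c(OC)c2)[C@@H](C(=O)OCC)[C@@H]1c1cc(OC)c(OC)c(OC)c1 | intermediate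
8 | all-trans-2,4-bis(3,4,5-trimethoxyphenyl)cyclobutane-1,3-dicarboxylic acid (meso) | OC(=O)[C@H]1[C@H](c2cc(OC)c(OC)c(OC)c2)[C@@H](C(=O)O)[C@@H]1c1cc(OC)c(OC)c(OC)c1 | intermediate
9 | 5,6-dihydropyridin-2(1H)-one | O=C1C=CCCN1 | starting material
10 | all-trans-2,4-bis(3,4,5-trimethoxyphenyl)cyclobutane-1,3-dicarbonyl dichloride (not isolated) | ClC(=O)[C@H]1[C@H](c2cc(OC)c(OC)c(OC)c2)[C@@H](C(Cl)=O)[C@@H]1c1cc(OC)c(OC)c(OC)c1 | intermediate
11 | lithium 2-oxo-5,6-dihydropyridin-1(2H)-ide (lithium salt of 9, not isolated) | [Li+].O=C1C=CCC[N-]1 | intermediate
12 | all-trans-1,1'-[2,4-bis(3,4,5-trimethoxyphenyl)cyclobutane-1,3-dicarbonyl]bis(5,6-dihydropyridin-2(1H)-one) (meso) | COc1cc([C@H]2[C@H](C(=O)N3CCC=CC3=O)[C@@H](c3cc(OC)c(OC)c(OC)c3)[C@@H]2C(=O)N2CCC=CC2=O)cc(OC)c1OC | target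

Total step count: 6. Longest linear sequence: 6 steps (1 and 2 to 3, 5, 6, 7, 8, 12).

Least certain steps

Step 3 (key step).
- What may go wrong: copper may open the cyclopropene to a vinylcarbene that is captured by the ester carbonyl (furan formation). The carbene may dimerise faster than it adds to a hindered, fully substituted double bond. The bicyclobutane may isomerise to a diene under heat or metal catalysis.
- Fallback (sets out from 5, comes back at 6): without any metal, 4 adds as a 1,3-dipole to the strained double bond of 5 (Et2O, rt, dark), again on the face anti to the ester, to give diethyl 1,5-bis(3,4,5-trimethoxyphenyl)-2,3-diazabicyclo[3.1.0]hex-2-ene-4,6-dicarboxylate F1. Direct irradiation (Pyrex filter, Et2O, −20 °C) expels dinitrogen and the 1,3-diradical closes to 6. The configuration at the diazo-derived carbon of F1 is not important, because it becomes a flap carbon that is equilibrated in step 5. F1 should be photolysed promptly and kept free of acid and base, since tautomerisation to the 2-pyrazoline would block the loss of dinitrogen.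

Step 4.
- What may go wrong: suprafacial delivery may be lost if a half-hydrogenated benzylic palladium species undergoes β-hydride elimination and re-addition, which would place the aryl groups trans. A lateral ring bond may also be cleaved, or the ring may be opened by acid on the support.
- Fallback (sets out from 7 obtained as a mixture of aryl epimers, comes back at 7): the benzylic C–H bonds at the aryl-bearing carbons are equilibrated by reversible hydrogen-atom transfer. This uses irradiation at 390 nm with (Bu4N)4W10O32 as hydrogen-abstracting photocatalyst and a catalytic diaryl disulfide as source of the hydrogen-donating thiol in MeCN, a known way of editing tertiary and benzylic stereocentres toward the more stable epimer. The arrangement with both aryl groups trans to both esters is the global minimum, and the ester carbons equilibrate under NaOEt, so the mixture should drain into 7. This path creates no compound outside the compound list (F0).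

Step 6.
- What may go wrong: the second acylation at a hindered acyl chloride may be incomplete. A ketene may form, with loss of configuration on kinetic re-protonation. The lactam anion may undergo conjugate addition or oligomerise, or deprotonate the imide product.
- Fallback (sets out from 10, comes back at 12): the lactam rings are built after the nitrogen is attached. Compound 10 with but-3-en-1-amine and Et3N in CH2Cl2 should give all-trans-N1,N3-di(but-3-en-1-yl)-2,4-bis(3,4,5-trimethoxyphenyl)cyclobutane-1,3-dicarboxamide F2. N-deprotonation with LiN(SiMe3)2 in THF at −78 °C and acryloyl chloride should give all-trans-N1,N3-diacryloyl-N1,N3-di(but-3-en-1-yl)-2,4-bis(3,4,5-trimethoxyphenyl)cyclobutane-1,3-dicarboxamide F3. Double ring-closing metathesis with the second-generation Grubbs catalyst RuCl2(=CHPh)(PCy3)(H2IMes) in CH2Cl2 at 40 °C closes both 5,6-dihydropyridin-2(1H)-one rings with loss of ethene and gives 12.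

Step 2.
- What may go wrong: carbene dimerisation may win over addition to a hindered internal alkyne. Furan formation from the alkyne–carbenoid adduct or partial second addition may also occur.
- Fallback (sets out from 2, comes back at 5; step 1 is then not needed): the terminal alkyne 2, a much better partner for the rhodium carbenoid, is cyclopropenated with 4 (Rh2(OAc)4, CH2Cl2, rt) to racemic ethyl 2-(3,4,5-trimethoxyphenyl)cycloprop-2-ene-1-carboxylate F4. The remaining vinylic C–H bond is then arylated with 1 in a Heck-type direct arylation of the cyclopropene (Pd(OAc)2, K2CO3, DMF, 30 °C), which gives 5.

Further compounds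

F1 | step 3 | diethyl 1,5-bis(3,4,5-trimethoxyphenyl)-2,3-diazabicyclo[3.1.0]hex-2-ene-4,6-dicarboxylate (6-ester exo, 4-ester trans to C6) | CCOC(=O)[C@H]1N=N[C@]2(c3cc(OC)c(OC)c(OC)c3)[C@@H](C(=O)OCC)[C@]12c1cc(OC)c(OC)c(OC)c1
F0 | step 4 | none | none
F2 | step 6 | all-trans-N1,N3-di(but-3-en-1-yl)-2,4-bis(3,4,5-trimethoxyphenyl)cyclobutane-1,3-dicarboxamide | C=CCCNC(=O)[C@H]1[C@H](c2cc(OC)c(OC)c(OC)c2)[C@@H](C(=O)NCCC=C)[C@@H]1c1cc(OC)c(OC)c(OC)c1
F3 | step 6 | all-trans-N1,N3-diacryloyl-N1,N3-di(but-3-en-1-yl)-2,4-bis(3,4,5-trimethoxyphenyl)cyclobutane-1,3-dicarboxamide | C=CCCN(C(=O)C=C)C(=O)[C@H]1[C@H](c2cc(OC)c(OC)c(OC)c2)[C@@H](C(=O)N(CCC=C)C(=O)C=C)[C@@H]1c1cc(OC)c(OC)c(OC)c1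
F4 | step 2 | ethyl 2-(3,4,5-trimethoxyphenyl)cycloprop-2-ene-1-carboxylate (racemic) | CCOC(=O)C1C=C1c1cc(OC)c(OC)c(OC)c1
A1 | alternative 1 | 3-(dicyanomethyl)-N-(quinolin-8-yl)-2-(3,4,5-trimethoxyphenyl)cyclobutane-1-carboxamide (aryl cis to amide, dicyanomethyl trans to aryl) | O=C(Nc1cccc2cccnc12)[C@@H]1[C@H](c2cc(OC)c(OC)c(OC)c2)[C@@H](C(C#N)C#N)C1
A2 | alternative 1 | N-(quinolin-8-yl)cyclobut-2-ene-1-carboxamide (racemic) | O=C(Nc1cccc2cccnc12)C1C=CC1
A3 | alternative 1 | malononitrile | N#CCC#N
A4 | alternative 2 | dimethyl all-trans-2,4-bis(4-hydroxy-3,5-dimethoxyphenyl)cyclobutane-1,3-dicarboxylate | COC(=O)[C@H]1[C@H](c2cc(OC)c(O)c(OC)c2)[C@@H](C(=O)OC)[C@@H]1c1cc(OC)c(O)c(OC)c1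
A5 | alternative 2 | dimethyl all-trans-2,4-bis[1,3-bis(dimethylamino)trimethinium-2-yl]cyclobutane-1,3-dicarboxylate bis(hexafluorophosphate) | COC(=O)[C@H]1[C@H](C(C=[N+](C)C)=CN(C)C)[C@@H](C(=O)OC)[C@@H]1C(C=[N+](C)C)=CN(C)C.F[P-](F)(F)(F)(F)F.F[P-](F)(F)(F)(F)F
A6 | alternative 2 | 1,3-dimethoxypropan-2-one | COCC(=O)COC
A7 | alternative 3 | methyl all-trans-3-(but-3-en-1-ylcarbamoyl)-2,4-bis(3,4,5-trimethoxyphenyl)cyclobutane-1-carboxylate | COC(=O)[C@H]1[C@H](c2cc(OC)c(OC)c(OC)c2)[C@@H](C(=O)NCCC=C)[C@@H]1c1cc(OC)c(OC)c(OC)c1
A8 | alternative 3 | methyl 3-diazo-4-oxo-2,5-bis(3,4,5-trimethoxyphenyl)cyclopentane-1-carboxylate (aryl groups cis to each other, ester trans to both) | COC(=O)[C@@H]1[C@@H](c2cc(OC)c(OC)c(OC)c2)C(=[N+]=[N-])C(=O)[C@H]1c1cc(OC)c(OC)c(OC)c1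
A9 | alternative 3 | but-3-en-1-amine | C=CCCN
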